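**Retrosynthetic overview**
1. The target is a 3,3''-linked biflavanone: unit 1 (4-methoxyphenyl, 2,3-trans) and unit 2 (4-hydroxyphenyl, 2'',3''-cis). All five phenols are carried as benzyl ethers and freed last.
2. Both pyranone rings C are disconnected in one operation at O1–C8a and C4–C4a, which removes both phloroglucinol rings A as 3,5-bis(benzyloxy)benzyne (double aryne relay annulation).
3. Enabling feature: in each unit O1 and the C4 carbonyl are ortho on ring A (C8a, C4a), and the C5 oxygen sits next to C4a. An aryne flanked by OBn therefore takes the C2 alkoxide at its remote carbon and the acyl group at its near carbon. The unit 1 C4 carbonyl and the unit 2 O1'' are 1,4-related across C3–C3'', so they can be tied as a temporary γ-lactone that releases the second alkoxide only after the first ring has closed.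
4. The lactone carrying all four stereocentres comes from an Evans syn-aldol/lactonisation (C2'', C3'') and an anti-aldol of the lactone enolate (C3, C2).
5. Ring order: temporary γ-lactone, then ring C of unit 1, then ring C of unit 2 (rings A and B are bought or made as arenes).

Key step: step 8

Remark: the alkoxides set free in step 8 are assumed to capture the aryne faster than they cleave by retro-aldol reaction; 3,5-bis(benzyloxy)phenol is taken as commercially available.

**Step 1**
Reactants: 1 (S)-4-benzyl-1,3-oxazolidin-2-one; 2 methyl 4-chloro-4-oxobutanoate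
Product: 3 methyl 4-[(4S)-4-benzyl-2-oxo-1,3-oxazolidin-3-yl]-4-oxobutanoate
Conditions: n-BuLi, THF, −78 °C; then 2, −78 to 0 °C
Reagents that add atoms: none
Why: N-acylation of the lithiated oxazolidinone by the acid chloride (standard imide formation), with no stereocentre touched.

**Step 2**
Reactants: 3 methyl 4-[(4S)-4-benzyl-2-oxo-1,3-oxazolidin-3-yl]-4-oxobutanoate; 4 4-(benzyloxy)benzaldehyde
Product: 6 (4S)-4-benzyl-3-{[(2S,3S)-2-[4-(benzyloxy)phenyl]-5-oxooxolan-3-yl]carbonyl}-1,3-oxazolidin-2-one, via syn-aldol adduct 5 (not isolated)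
Conditions: Bu2BOTf, iPr2NEt, CH2Cl2, −78 to 0 °C; 4; H2O2, pH 7 buffer, MeOH, 0 °C; cat. PPTS, CH2Cl2, rt
Reagents that add atoms: none
Why: Evans syn-aldol reaction through the Z-boron enolate of the imide and a chair Zimmerman–Traxler transition state, in which the benzyl group of the auxiliary blocks one enolate face and so sets the future C3'' and C2'' (both S); the γ-hydroxy ester then lactonises to the 2,3-trans γ-lactone (tandem aldol–lactonisation).

**Step 3**
Reactants: 6 (4S)-4-benzyl-3-{[(2S,3S)-2-[4-(benzyloxy)phenyl]-5-oxooxolan-3-yl]carbonyl}-1,3-oxazolidin-2-one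
Product: 7 (2S,3S)-2-[4-(benzyloxy)phenyl]-5-oxooxolane-3-carboxylic acid
Conditions: LiOH, H2O2, THF/H2O, 0 °C; Na2SO3; HCl to pH 2
Reagents that add atoms: hydrogen peroxide, OO
Why: hydroperoxide attacks the exocyclic imide carbonyl selectively (standard auxiliary cleavage), any opened lactone re-closes on acidification, and the stereocentres are not touched.

**Step 4**
Reactants: 7 (2S,3S)-2-[4-(benzyloxy)phenyl]-5-oxooxolane-3-carboxylic acid
Product: 8 (2S,3S)-2-[4-(benzyloxy)phenyl]-N-methoxy-N-methyl-5-oxooxolane-3-carboxamide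
Conditions: MeNHOMe·HCl, EDC·HCl, HOBt, N-methylmorpholine, CH2Cl2, 0 °C to rt
Reagents that add atoms: N,O-dimethylhydroxylamine hydrochloride, CNOC.Cl
Why: carbodiimide amide coupling through the HOBt ester under weakly basic conditions, which should leave the α-stereocentre intact (the trans-lactone is also the more stable epimer).

**Step 5**
Reactants: 8 (2S,3S)-2-[4-(benzyloxy)phenyl]-N-methoxy-N-methyl-5-oxooxolane-3-carboxamide; 9 4-methoxybenzaldehyde
Product: 11 (2S,3S,4R)-2-[4-(benzyloxy)phenyl]-N-methoxy-4-[(S)-(4-methoxyphenyl)(trimethylsilyloxy)methyl]-N-methyl-5-oxooxolane-3-carboxamide, via lithium aldolate 10 (not isolated)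
Conditions: LiN(SiMe3)2, THF, −78 °C; 9; Me3SiCl, −78 to −40 °C
Reagents that add atoms: chlorotrimethylsilane, C[Si](C)(C)Cl
Why: kinetic deprotonation at the lactone CH2 (more acidic and less hindered than the tertiary α-CH of the Weinreb amide) gives the lactone enolate of fixed E geometry, which should add to the aldehyde on the ring face opposite the C3 carboxamide through a closed Zimmerman–Traxler transition state to give the anti-aldol (future C3 of unit 1 trans on the lactone, future C2 as S), and silyl trapping blocks retro-aldol equilibration.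

**Step 6**
Reactants: 12 3,5-bis(benzyloxy)phenol
Product: 13 3,5-bis(benzyloxy)-2-bromophenol
Conditions: NBS, CH2Cl2, −78 °C to rt
Reagents that add atoms: N-bromosuccinimide, O=C1CCC(=O)N1Br
Why: electrophilic bromination of the activated phenol, expected at low temperature in a non-polar solvent to go ortho to the hydroxyl group (the two ortho positions are equivalent).

**Step 7**
Reactants: 13 3,5-bis(benzyloxy)-2-bromophenol
Product: 16 3,5-bis(benzyloxy)-2-(trimethylsilyl)phenyl trifluoromethanesulfonate, via aryl silyl ether 14 (not isolated), via lithium silylphenoxide 15 (not isolated)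
Conditions: HN(SiMe3)2, THF, 70 °C; concentrate; n-BuLi, THF, −100 to −78 °C; Tf2O, −100 °C to rt
Reagents that add atoms: hexamethyldisilazane, C[Si](C)(C)N[Si](C)(C)C; trifluoromethanesulfonic anhydride, O=S(=O)(OS(=O)(=O)C(F)(F)F)C(F)(F)F
Why: O-silylation, bromine–lithium exchange with retro-Brook migration of silicon from O to C, and triflation of the resulting phenoxide (the standard route to ortho-silylaryl triflates).

**Step 8**
Reactants: 11 (2S,3S,4R)-2-[4-(benzyloxy)phenyl]-N-methoxy-4-[(S)-(4-methoxyphenyl)(trimethylsilyloxy)methyl]-N-methyl-5-oxooxolane-3-carboxamide; 16 3,5-bis(benzyloxy)-2-(trimethylsilyl)phenyl trifluoromethanesulfonate (3 equiv used, 2 enter the product)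
Product: 19 (2S,3R)-5,7-bis(benzyloxy)-3-[(2S,3S)-5,7-bis(benzyloxy)-2-[4-(benzyloxy)phenyl]-4-oxochroman-3-yl]-2-(4-methoxyphenyl)chroman-4-one, via 3,5-bis(benzyloxy)benzyne 17 (not isolated), via mono-annulated caesium alkoxide 18 (not isolated)
Conditions: CsF (6 equiv), 18-crown-6, THF, 0 °C to rt, slow addition of 16; then AcOH, 0 °C
Reagents that add atoms: none
Why: Proposed new method: fluoride unmasks the caesium alkoxide of 11 and turns 16 into aryne 17; the alkoxide adds to the aryne carbon remote from the flanking OBn, the aryl anion formed next to that OBn attacks the lactone carbonyl, and collapse of the tetrahedral intermediate opens the lactone to the second alkoxide 18, which repeats the addition and acylates on the Weinreb amide with loss of MeN(OMe)−, so both O1–C8a and both C4–C4a bonds form in one flask. The closest known reaction type is the CsF-mediated annulation of arynes with salicylates to xanthones (heteroatom addition, then intramolecular acyl substitution by the aryl anion), together with acyl-alkylation of 3-alkoxyarynes; it is extended here to aliphatic alkoxides and to a lactone-to-alkoxide relay. Each pyranone ring closes by 6-exo-trig attack of the aryl carbanion on a C=O group (lactone for unit 1, Weinreb amide for unit 2), and the seven-membered closure onto the more distant carbonyl should be slower. No stereocentre is created: C2, C3, C3'' and C2'' are carried over from 11 because no bond to them is made or broken. The regioselectivity needed (oxygen at the future C8a, acyl at the future C4a beside the C5 oxygen) is secured by the OBn group next to the triple bond, which distorts the aryne and stabilises the anion inductively at the adjacent carbon. Acylation should win over protonation of the aryl anion and over retro-aldol cleavage because the alkoxide is released from a silyl ether without any O–H proton, the lactone keeps the second alkoxide masked until the first ring is closed, and the Weinreb amide has a poor enolate leaving group and a tetrahedral adduct that can shield C3'' from enolisation until the acidic quench.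

**Step 9**
Reactants: 19 (2S,3R)-5,7-bis(benzyloxy)-3-[(2S,3S)-5,7-bis(benzyloxy)-2-[4-(benzyloxy)phenyl]-4-oxochroman-3-yl]-2-(4-methoxyphenyl)chroman-4-one
Product: 20 (2S,3R)-5,7-dihydroxy-3-[(2S,3S)-5,7-dihydroxy-2-(4-hydroxyphenyl)-4-oxochroman-3-yl]-2-(4-methoxyphenyl)chroman-4-one
Conditions: H2 (1 atm), Pd/C (palladium on carbon), EtOAc/THF, rt
Reagents that add atoms: none
Why: hydrogenolysis of the five benzyl ethers under neutral conditions, which should spare the methyl ether and the chelated aryl ketones and should not epimerise the base-sensitive cis unit.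

**Compound list**
1 | (S)-4-benzyl-1,3-oxazolidin-2-one | O=C1N[C@@H](Cc2ccccc2)CO1 | starting material
2 | methyl 4-chloro-4-oxobutanoate | COC(=O)CCC(Cl)=O | starting material
3 | methyl 4-[(4S)-4-benzyl-2-oxo-1,3-oxazolidin-3-yl]-4-oxobutanoate | COC(=O)CCC(=O)N1[C@@H](Cc2ccccc2)COC1=O | intermediate
4 | 4-(benzyloxy)benzaldehyde | O=Cc1ccc(OCc2ccccc2)cc1 | starting material
5 | methyl (3S)-3-{(S)-[4-(benzyloxy)phenyl](hydroxy)methyl}-4-[(4S)-4-benzyl-2-oxo-1,3-oxazolidin-3-yl]-4-oxobutanoate (syn-aldol adduct, not isolated) | COC(=O)C[C@H](C(=O)N1[C@@H](Cc2ccccc2)COC1=O)[C@H](O)c1ccc(OCc2ccccc2)cc1 | intermediate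
6 | (4S)-4-benzyl-3-{[(2S,3S)-2-[4-(benzyloxy)phenyl]-5-oxooxolan-3-yl]carbonyl}-1,3-oxazolidin-2-one | O=C1C[C@H](C(=O)N2[C@@H](Cc3ccccc3)COC2=O)[C@@H](c2ccc(OCc3ccccc3)cc2)O1 | intermediate
7 | (2S,3S)-2-[4-(benzyloxy)phenyl]-5-oxooxolane-3-carboxylic acid | O=C1C[C@H](C(=O)O)[C@@H](c2ccc(OCc3ccccc3)cc2)O1 | intermediate
8 | (2S,3S)-2-[4-(benzyloxy)phenyl]-N-methoxy-N-methyl-5-oxooxolane-3-carboxamide | O=C1C[C@H](C(=O)N(C)OC)[C@@H](c2ccc(OCc3ccccc3)cc2)O1 | intermediate
9 | 4-methoxybenzaldehyde | COc1ccc(C=O)cc1 | starting material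
10 | lithium alkoxide of (2S,3S,4R)-2-[4-(benzyloxy)phenyl]-4-[(S)-hydroxy(4-methoxyphenyl)methyl]-N-methoxy-N-methyl-5-oxooxolane-3-carboxamide (not isolated) | COc1ccc(cc1)[C@@H]([O-])[C@@H]1C(=O)O[C@H](c2ccc(OCc3ccccc3)cc2)[C@H]1C(=O)N(C)OC.[Li+] | intermediate
11 | (2S,3S,4R)-2-[4-(benzyloxy)phenyl]-N-methoxy-4-[(S)-(4-methoxyphenyl)(trimethylsilyloxy)methyl]-N-methyl-5-oxooxolane-3-carboxamide | COc1ccc(cc1)[C@@H](O[Si](C)(C)C)[C@@H]1C(=O)O[C@H](c2ccc(OCc3ccccc3)cc2)[C@H]1C(=O)N(C)OC | intermediate
12 | 3,5-bis(benzyloxy)phenol | Oc1cc(OCc2ccccc2)cc(OCc2ccccc2)c1 | starting material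
13 | 3,5-bis(benzyloxy)-2-bromophenol | Oc1cc(OCc2ccccc2)cc(OCc2ccccc2)c1Br | intermediate
14 | [3,5-bis(benzyloxy)-2-bromophenoxy]trimethylsilane (not isolated) | C[Si](C)(C)Oc1cc(OCc2ccccc2)cc(OCc2ccccc2)c1Br | intermediate
15 | lithium 3,5-bis(benzyloxy)-2-(trimethylsilyl)phenoxide (not isolated) | [Li+].[O-]c1cc(OCc2ccccc2)cc(OCc2ccccc2)c1[Si](C)(C)C | intermediate
16 | 3,5-bis(benzyloxy)-2-(trimethylsilyl)phenyl trifluoromethanesulfonate | C[Si](C)(C)c1c(OCc2ccccc2)cc(OCc2ccccc2)cc1OS(=O)(=O)C(F)(F)F | intermediate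
17 | 3,5-bis(benzyloxy)benzyne (not isolated) | C1#CC(OCc2ccccc2)=CC(OCc2ccccc2)=C1 | intermediate
18 | caesium alkoxide of (2S,3S)-2-[(2S,3R)-5,7-bis(benzyloxy)-2-(4-methoxyphenyl)-4-oxochroman-3-yl]-3-[4-(benzyloxy)phenyl]-3-hydroxy-N-methoxy-N-methylpropanamide (not isolated) | COc1ccc([C@H]2Oc3cc(OCc4ccccc4)cc(OCc4ccccc4)c3C(=O)[C@@H]2[C@H](C(=O)N(C)OC)[C@H]([O-])c2ccc(OCc3ccccc3)cc2)cc1.[Cs+] | intermediate
19 | (2S,3R)-5,7-bis(benzyloxy)-3-[(2S,3S)-5,7-bis(benzyloxy)-2-[4-(benzyloxy)phenyl]-4-oxochroman-3-yl]-2-(4-methoxyphenyl)chroman-4-one | COc1ccc([C@H]2Oc3cc(OCc4ccccc4)cc(OCc4ccccc4)c3C(=O)[C@@H]2[C@@H]2C(=O)c3c(OCc4ccccc4)cc(OCc4ccccc4)cc3O[C@@H]2c2ccc(OCc3ccccc3)cc2)cc1 | intermediate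
20 | (2S,3R)-5,7-dihydroxy-3-[(2S,3S)-5,7-dihydroxy-2-(4-hydroxyphenyl)-4-oxochroman-3-yl]-2-(4-methoxyphenyl)chroman-4-one | COc1ccc([C@H]2Oc3cc(O)cc(O)c3C(=O)[C@@H]2[C@@H]2C(=O)c3c(O)cc(O)cc3O[C@@H]2c2ccc(O)cc2)cc1 | target

**Totals**
Total step count: 9. Longest linear sequence: 7 steps (steps 1, 2, 3, 4, 5, 8, 9); steps 6 and 7 make the aryne precursor in a side branch.

**Steps most likely to fail**

1. Step 8 (proposed new method). Risks: retro-aldol cleavage or base-mediated epimerisation (enolisation, retro-oxa-Michael opening) of the free alkoxides before they capture the aryne; protonation of the aryl anion before it acylates.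
   Fallback by known chemistry, making the same two bonds per ring in separate operations (aryllithium acylation for C4–C4a, intramolecular SNAr for O1–C8a). 1,3-Bis(benzyloxy)-5-fluorobenzene F1 (from 5-fluororesorcinol, BnBr, K2CO3) is brominated (NBS, MeCN) para to one OBn to give 1,5-bis(benzyloxy)-2-bromo-3-fluorobenzene F2. Bromine–lithium exchange (n-BuLi, THF, −78 °C) gives [2,4-bis(benzyloxy)-6-fluorophenyl]lithium F3. Two equivalents of it add at −78 °C to the lactone carbonyl and to the Weinreb amide of 11 and give, after work-up, the bis(2-fluoroaryl) diketone F4. CsF and Cs2CO3 in DMF then remove the silyl group, and both alkoxides displace the ortho fluorides activated by the ketones, with retention at C2 and C2''. This gives 19, where the route is rejoined.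

2. Step 5. Risks: poor diastereoselectivity at the carbinol centre (syn- instead of anti-aldol) and retro-aldol equilibration before silyl trapping.
   Fallback: from 8, C-acylation of the lithium enolate (LiN(SiMe3)2, 2 equiv; 4-methoxybenzoyl chloride) gives the β-keto lactone (2S,3S,4R)-2-[4-(benzyloxy)phenyl]-N-methoxy-4-(4-methoxybenzoyl)-N-methyl-5-oxooxolane-3-carboxamide F5, whose C4 substituent settles trans by enolisation. Reagent-controlled reduction with (R)-2-methyl-CBS-oxazaborolidine and catecholborane (4-methoxyphenyl as the large group) should give the (S)-carbinol, the free aldol F6. Me3SiCl and imidazole then return to 11.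

3. Step 6. Risks: bromination para to the hydroxyl group (between the two OBn groups) or over-bromination instead of mono-ortho-bromination.
   Fallback: from 12, carbamoylation (iPrNCO, cat. Et3N) gives 3,5-bis(benzyloxy)phenyl N-isopropylcarbamate F7. N-Silylation and carbamate-directed ortho-lithiation (Me3SiOTf, TMEDA; n-BuLi, Et2O, −78 °C; Me3SiCl) at the position between the carbamate and OBn give 3,5-bis(benzyloxy)-2-(trimethylsilyl)phenyl N-isopropylcarbamate F8. Et2NH and DBU (MeCN, 40 °C) cleave the carbamate to 3,5-bis(benzyloxy)-2-(trimethylsilyl)phenol F9, and PhNTf2 gives 16, which skips 13 to 15.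

**Further compounds**
F1 | step 8 | 1,3-bis(benzyloxy)-5-fluorobenzene | Fc1cc(OCc2ccccc2)cc(OCc2ccccc2)c1
F2 | step 8 | 1,5-bis(benzyloxy)-2-bromo-3-fluorobenzene | Fc1cc(OCc2ccccc2)cc(OCc2ccccc2)c1Br
F3 | step 8 | [2,4-bis(benzyloxy)-6-fluorophenyl]lithium | [Li]c1c(F)cc(OCc2ccccc2)cc1OCc1ccccc1
F4 | step 8 | (2S,3R)-2-[(S)-[4-(benzyloxy)phenyl](hydroxy)methyl]-1,4-bis[2,4-bis(benzyloxy)-6-fluorophenyl]-3-[(S)-(4-methoxyphenyl)(trimethylsilyloxy)methyl]butane-1,4-dione | COc1ccc(cc1)[C@@H](O[Si](C)(C)C)[C@H](C(=O)c1c(F)cc(OCc2ccccc2)cc1OCc1ccccc1)[C@H](C(=O)c1c(F)cc(OCc2ccccc2)cc1OCc1ccccc1)[C@H](O)c1ccc(OCc2ccccc2)cc1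
F5 | step 5 | (2S,3S,4R)-2-[4-(benzyloxy)phenyl]-N-methoxy-4-(4-methoxybenzoyl)-N-methyl-5-oxooxolane-3-carboxamide | COc1ccc(cc1)C(=O)[C@@H]1C(=O)O[C@H](c2ccc(OCc3ccccc3)cc2)[C@H]1C(=O)N(C)OC
F6 | step 5 | (2S,3S,4R)-2-[4-(benzyloxy)phenyl]-4-[(S)-hydroxy(4-methoxyphenyl)methyl]-N-methoxy-N-methyl-5-oxooxolane-3-carboxamide | COc1ccc(cc1)[C@@H](O)[C@@H]1C(=O)O[C@H](c2ccc(OCc3ccccc3)cc2)[C@H]1C(=O)N(C)OC
F7 | step 6 | 3,5-bis(benzyloxy)phenyl N-isopropylcarbamate | CC(C)NC(=O)Oc1cc(OCc2ccccc2)cc(OCc2ccccc2)c1
F8 | step 6 | 3,5-bis(benzyloxy)-2-(trimethylsilyl)phenyl N-isopropylcarbamate | CC(C)NC(=O)Oc1cc(OCc2ccccc2)cc(OCc2ccccc2)c1[Si](C)(C)C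
F9 | step 6 | 3,5-bis(benzyloxy)-2-(trimethylsilyl)phenol | Oc1cc(OCc2ccccc2)cc(OCc2ccccc2)c1[Si](C)(C)C
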